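## Structural features

The target is a trans-fused bicyclo[5.3.0]decane. Ring A is a cyclopentanone: C1 (quaternary, angular methyl), C2 (ketone), C3 (methylene), C4 (tertiary carbinol carrying the isopropyl group) and C5 (ring-fusion methine). Ring B is a cycloheptene: C5, C6 (4-methoxybenzoate), C7, C8 (methyl), C9, C10 and C1, with the olefin at C8=C9; the rings share the C1–C5 bond. The stereocentres C1, C5, C4 and C6 are contiguous: C5 sits between the two fully substituted carbons C1 and C4 and next to C6. The angular methyl and H5 are trans, the C4 hydroxyl lies on the face of the angular methyl, and the C6 ester is equatorial on ring B, on the face of H5. Fragile elements are the β-hydroxy ketone made by the C2 carbonyl and the C4 hydroxyl (retro-aldol opening of ring A, dehydration to a C3=C4 enone), the aryl ester (base, acyl shift to the C4 hydroxyl), and the C8=C9 olefin, which is β,γ to C6 and can slip into conjugation whenever C6 is a ketone. The real difficulty is threefold: two quaternary carbons must be built on either side of C5 with a trans five–seven fusion, ring B must be closed with its olefin in a defined place, and two carbons that pass through the ketone level (C2 and C6) must be told apart. The key step uses the fact that, in ring A, C5 and C1 are the β- and α-carbons of the C2 ketone, so a 2-methylcyclopent-2-enone that already carries the C4 carbinol can take up the C6–C7 unit at C5 and the C10–C9–C8 unit at C1 in one operation; C4 steers the first bond and the new C5 substituent steers the second.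

## Logic of the disconnections

**26 from 25.** No skeletal bond is cut; the C2 carbonyl is traced back to a C2 carbinol (C2–H). The β-hydroxy ketone of 26 is best unveiled last under neutral conditions. With C2 at the alcohol level from 17 to 25, C6 is the only ketone present while ring B is built, so one enolisation and one reduction suffice without any selection between two carbonyls. The price is two steps. The forward step must oxidise a secondary alcohol next to a quaternary carbon without touching a tertiary alcohol, an ester and an olefin.

**25 from 24, and 24 from 22 and 23.** The two O–Si bonds and the C6 O–acyl bond are cut. 23 is commercial and 22 has a single free hydroxyl, so the acylation needs no selectivity. The demands are acylation of a secondary alcohol next to the ring-fusion carbon, and a desilylation that does not move the ester to the C4 oxygen.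

**22 from 21.** The C6–H bond is cut, giving the C6 ketone, which is the oxidation level at which ring closure delivers C6. The wanted epimer is the equatorial, more stable alcohol. The forward reduction must therefore run under thermodynamic control, and must act before the C8=C9 olefin of 21 can move into conjugation.

**21 from 20, 20 from 19, 19 from 18.** The C7–C8 bond of ring B is cut. C7 is α to the C6 carbonyl and C8 ends as an olefinic carbon, so the precursors are a C6=C7 enol ether and a C9≡C8 alkyne; the olefin then appears at C8=C9 with no later adjustment. Ring B is reduced to two arms on ring A: an acetyl group at C5 (19), itself the Wacker product of a vinyl group (18), and a but-2-ynyl group at C1. The demands are 7-endo rather than 6-exo closure, enol ether formation towards C7 only, and Markovnikov oxidation of a hindered vinyl group.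

**18 from 17, and 17 from 16.** O–Si bonds and the C2–H bond; the skeleton is unchanged. This is the entry to the C2 detour. 16 has its C4 hydroxyl free, which allows a hydroxyl-directed reduction to a single diol. The demands are reduction of the C2 ketone without touching alkyne or alkene, and silylation of a hindered tertiary alcohol.

**16 from 12, 13 and 14.** The C5–C6 and C1–C10 bonds are cut. They are the bonds to the β- and α-carbons of the C2 ketone, so one conjugate addition and one enolate alkylation form them in a single flask. The gain is large: 12 is a small enone with one stereocentre, 13 and 14 are commercial, and every carbon of ring B is delivered. The demands are addition at C5 anti to the isopropyl group, alkylation at C1 anti to the new vinyl group, 1,4- over 1,2-addition, and C-alkylation of a hindered tetrasubstituted enolate. The C4 hydroxyl of 12 is deliberately left free: as an alkoxide it is the smaller substituent at C4, it may direct the organometallic to its own face, and it cannot be eliminated.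

**12 from 9 (through 10 and 11).** The C1=C5 enone bond is cut by a retro-aldol condensation, and the C2 carbonyl is masked as a dithiane. This leaves an acyclic chain with one stereocentre. The aldehyde of 10 has no α-hydrogen, so only one aldol mode gives a five-membered ring; the base must be mild because 10 is a β-hydroxy ketone.

**9 from 8, and 8 from 5 and 6 (through 7).** The C3–C2 bond is cut between an epoxide CH2 and an acyl-anion equivalent. 5 is a six-carbon chiral epoxide and 6 is commercial. The demands are SN2 opening at the CH2 terminus of a 2,2-disubstituted epoxide by a hindered carbanion in the presence of a free hydroxyl, and oxidation of a primary alcohol beside sulfur.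

**5 from 4, 4 from 3, 3 from 1 and 2.** In turn: the epoxide C–O bonds (asymmetric epoxidation sets C4), the carbinol C–H bond, and the C=CH2 bond to formaldehyde. The starting materials are two bulk aldehydes. The demands are enantioface selection on a 2-substituted allylic alcohol and careful handling of volatile six-carbon compounds.

## Other disconnections considered

**Alternative 1:** The cut is C5–C6, with C1 set earlier by desymmetrising reduction of a prochiral diketone.
- Forward step: the alkenyl triflate aldehyde A1 is treated with CrCl2 and catalytic NiCl2 (Nozaki–Hiyama–Kishi reaction). Oxidative addition, transfer to chromium and intramolecular carbonyl addition close ring B and give the bicyclic allylic alcohol A2.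
- In favour: the quaternary C1 comes from a well-established desymmetrisation. The closure has no regiochemical ambiguity, which makes it better than the gold closure of the chosen plan. C6 arrives directly as a carbinol. The C8=C9 olefin comes in with the side chain and never sits β,γ to a ketone, also better than the chosen plan.
- Against: A2 has neither C4 nor C5 in place. C5–H must be set by hydroboration of the C4=C5 olefin anti to the angular methyl. C4 must then be made by oxidation and isopropyl addition to a carbonyl that is α to the epimerisable ring-fusion carbon and β to the C6 oxygen, so enolisation, reduction by the hindered organometallic and β-elimination all compete, and the face of addition is not obviously right. The C6 configuration rests on the diastereoselectivity of a seven-membered closure, and the (Z)-trisubstituted olefin must be made selectively in the side chain.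
- Comparison: structurally both plans reach the trans five–seven system, but here the stereocentres are set one at a time (C1, C6, C5, C4), whereas the chosen plan sets C4 first and lets it control C5 and C1 in one step. Mechanistically the closure is more reliable and the C4 construction less reliable. In step count the two are about equal up to ring closure and this plan is longer afterwards.

**Alternative 2:** The cuts are C1–C5 and C1–C10, both bonds to the quaternary carbon.
- Forward step: Rh2(OAc)4 decomposes the α-diazo ketone A3. The methyl-bearing carbenoid carbon adds across the ipso–ortho bond of the arene, and cyclopropanation with electrocyclic opening (Buchner reaction) closes ring A and turns the arene into the cycloheptatriene of A4.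
- In favour: the whole bicyclic skeleton and the quaternary C1 come from one step on an aromatic precursor. It forms two skeletal bonds, the equal of the chosen key step, and closes two rings where the chosen step closes none, which is better. C2 (ketone) and C6 (methyl enol ether) emerge already differentiated, a clear advantage over the chosen plan with its reduction–oxidation detour at C2.
- Against: a carbenoid with an α-methyl group is prone to 1,2-hydride shift before it reaches the arene. The arene offers two ortho positions and C–H insertion as further outlets. The configuration of C1 relative to C4 depends on which arene face is used, with only a remote centre to decide. In A4 one olefin must be kept in a new position (C8=C9), C5–H must be introduced trans to the angular methyl, and C6 must be brought to the equatorial alcohol, all by selective reductions of a conjugated system beside a β-silyloxy ketone.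
- Comparison: structurally it is the more convergent plan. Mechanistically its key step has more competing pathways and less stereocontrol, and the trans fusion is left to a late protonation or hydrogenation. In step count the front end is shorter, but the redox trimming of the triene is likely to cancel that gain.

**Alternative 3:** The cut is C1–C10, with ring B made before ring A.
- Forward step: the seven-membered lactone A5 is enolised with lithium diisopropylamide, silylated on oxygen and heated. The [3,3] shift (Ireland–Claisen ring contraction) through a ring-enforced boat forms C1–C10, breaks the C8–O bond and gives the cycloheptenecarboxylic acid A6.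
- In favour: the quaternary C1 is made by chirality transfer with the enolate geometry fixed by the lactone ring. C5 and C6 are set beforehand, C6 already as the correct carbinol, which is better than the reduction of the chosen plan. The C8=C9 olefin is placed unambiguously, also better than the gold closure.
- Against: A5 needs a stereodefined tertiary allylic carbinol and its lactonisation into a seven-membered ring, and such an ester can ionise on heating. In A6 ring A does not yet exist; it must be built from the C2 carboxyl and the C5 vinyl group, including the C4 carbinol, which would be set last with no neighbouring control element as close as in the chosen plan. C2 must be changed from acid to ketone while the C2–C3 bond is formed.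
- Comparison: structurally the two plans mirror each other (ring B first against ring A first). Mechanistically the rearrangement is the equal of the conjugate addition–alkylation in reliability of stereochemical transfer, but the harder half of the molecule (C4 beside C5) is left for the end. In step count it is expected to be longer, because lactone and ring A each need several steps.

Key step: step 7

Remark on the chemistry: the locants C1–C10 defined above are used for all intermediates; the carbinol configuration created at C2 in step 8 is temporary because C2 returns to a ketone in step 16; alkoxide forms of numbered compounds are not numbered separately.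

Step 1
Reactants: 1 3-methylbutanal (isovaleraldehyde); 2 formaldehyde (37 % aqueous)
Product: 3 3-methyl-2-methylidenebutanal
Conditions: 2 (aq.), pyrrolidine (10 mol %), EtCO2H (10 mol %), i-PrOH, 45 °C
Reagents that add atoms: none
Why: Amine-catalysed Mannich condensation of the aldehyde with formaldehyde followed by loss of the amine (α-methylenation); 1 has a single enolisable position and the product cannot enolise further, and no stereocentre is formed.

Step 2
Reactants: 3 3-methyl-2-methylidenebutanal
Product: 4 3-methyl-2-methylidenebutan-1-ol
Conditions: NaBH4, CeCl3·7H2O, MeOH, 0 °C
Reagents that add atoms: none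
Why: Luche reduction: CeCl3 directs borohydride to the carbonyl carbon, so the 1,1-disubstituted olefin survives and the allylic alcohol results.

Step 3
Reactants: 4 3-methyl-2-methylidenebutan-1-ol
Product: 5 [(2R)-2-(propan-2-yl)oxiran-2-yl]methanol
Conditions: t-BuOOH, Ti(Oi-Pr)4 (10 mol %), D-(−)-diisopropyl tartrate (12 mol %), 4 Å molecular sieves, CH2Cl2, −20 °C
Reagents that add atoms: tert-butyl hydroperoxide, CC(C)(C)OO
Why: Sharpless asymmetric epoxidation of a 2-substituted allylic alcohol; the L-(+) ester turns 2-methylprop-2-en-1-ol into its S epoxide, so the D-(−) ester should deliver oxygen to the opposite face and give the R epoxide (the isopropyl group, like methyl, is the lowest-ranked substituent), which sets the future C4. Catalytic titanium with sieves at low temperature limits opening of the sensitive 2,2-disubstituted epoxide.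

Step 4
Reactants: 5 [(2R)-2-(propan-2-yl)oxiran-2-yl]methanol; 6 2-ethyl-1,3-dithiane
Product: 8 (2R)-2-[(2-ethyl-1,3-dithian-2-yl)methyl]-3-methylbutane-1,2-diol, via 2-ethyl-2-lithio-1,3-dithiane 7 (not isolated)
Conditions: 6 (2.3 equiv), n-BuLi (2.2 equiv), THF, −30 °C; then 5, DMPU, −30 → 0 °C; aq. NH4Cl
Reagents that add atoms: none
Why: Corey–Seebach umpolung: the lithiated dithiane opens the epoxide by SN2 attack at its unsubstituted CH2, so the quaternary carbon keeps its configuration; one equivalent of the anion is consumed by the hydroxyl. The Payne rearrangement open to the epoxy alkoxide is degenerate here (it returns the same enantiomer), so it cannot erode the enantiomeric purity.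

Step 5
Reactants: 8 (2R)-2-[(2-ethyl-1,3-dithian-2-yl)methyl]-3-methylbutane-1,2-diol
Product: 9 (2R)-2-[(2-ethyl-1,3-dithian-2-yl)methyl]-2-hydroxy-3-methylbutanal
Conditions: SO3·pyridine, DMSO, i-Pr2NEt, CH2Cl2, 0 °C; aq. NaHCO3
Reagents that add atoms: none
Why: Parikh–Doering oxidation: activated dimethyl sulfoxide oxidises the primary alcohol only, the tertiary hydroxyl cannot be oxidised and the thioacetal is not attacked; the aldehyde has no α-hydrogen and cannot epimerise.

Step 6
Reactants: 9 (2R)-2-[(2-ethyl-1,3-dithian-2-yl)methyl]-2-hydroxy-3-methylbutanal
Product: 12 (4R)-4-hydroxy-2-methyl-4-(propan-2-yl)cyclopent-2-en-1-one, via keto aldehyde 10 (not isolated), via cyclic aldol 11 (not isolated)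
Conditions: MeI, CaCO3, MeCN/H2O (4:1), 45 °C; filter, concentrate; then K2CO3 (cat.), MeOH, 0 °C → rt
Reagents that add atoms: water, O
Why: S-Methylation and hydrolysis unmask the ketone without an oxidant; mild base then effects the intramolecular aldol condensation, in which the enolate on the ethyl side closes a five-membered ring on the non-enolisable aldehyde and the aldol loses water by E1cB. C4 is not involved and keeps its configuration.

Step 7
Reactants: 12 (4R)-4-hydroxy-2-methyl-4-(propan-2-yl)cyclopent-2-en-1-one; 13 vinylmagnesium bromide; 14 1-bromobut-2-yne
Product: 16 (2R,3R,4R)-2-(but-2-yn-1-yl)-3-ethenyl-4-hydroxy-2-methyl-4-(propan-2-yl)cyclopentan-1-one, via magnesium enolate 15 (not isolated)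
Conditions: 13 (2.5 equiv), CuBr·SMe2 (20 mol %), THF, −78 → −40 °C; then 14, DMPU, −40 → 0 °C; aq. NH4Cl
Reagents that add atoms: none
Why: Copper-mediated conjugate addition followed by enolate alkylation, the known three-component vicinal difunctionalisation of cyclopentenones. The first equivalent of 13 turns the C4 hydroxyl into its magnesium alkoxide, and the vinylcopper species formed from 13 and CuBr·SMe2 then adds to the β-carbon C5 to give the tetrasubstituted enolate 15 (C1=C2). C5 is set by C4: the vinyl group enters anti to the isopropyl group, the alkoxide oxygen being the smaller substituent and, if it coordinates the organometallic, directing to the same face, so both effects agree. C1 is set by C5: 14 reacts by direct SN2 displacement at its CH2 on the enolate face anti to the new vinyl group, so C6 and C10 end trans and the later ring fusion is fixed before ring B exists. No ring is closed; the step forms C5–C6 and C1–C10 and loads ring A with every carbon of ring B. The selectivities needed are 1,4- over 1,2-addition (copper, low temperature), C- over O-alkylation and SN2 over SN2′ attack on the propargylic bromide (polar cosolvent, reactive primary bromide), and alkylation before the enolate can equilibrate towards C3. Leaving the C4 oxygen as an alkoxide also removes any β-elimination pathway, since an oxide cannot leave.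

Step 8
Reactants: 16 (2R,3R,4R)-2-(but-2-yn-1-yl)-3-ethenyl-4-hydroxy-2-methyl-4-(propan-2-yl)cyclopentan-1-one
Product: 17 (1R,3S,4R,5R)-4-(but-2-yn-1-yl)-5-ethenyl-4-methyl-1-(propan-2-yl)cyclopentane-1,3-diol
Conditions: Me4NBH(OAc)3, MeCN/AcOH (1:1), −20 °C → rt
Reagents that add atoms: none
Why: Hydroxyl-directed (Evans–Saksena type) reduction: the acetoxyborohydride exchanges onto the C4 hydroxyl and delivers hydride to C2 from that face, which should give the 2,4-trans diol as one isomer; alkene and alkyne are inert. The carbinol is a temporary mask, so that C6 is the only carbonyl when the enol ether is made (step 11) and when a ketone is reduced (step 13).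

Step 9
Reactants: 17 (1R,3S,4R,5R)-4-(but-2-yn-1-yl)-5-ethenyl-4-methyl-1-(propan-2-yl)cyclopentane-1,3-diol
Product: 18 bis(triethylsilyl) ether of 17 (C2 and C4 oxygens silylated; 1R,2S,4R,5R in the C1–C10 locants)
Conditions: Et3SiOTf, 2,6-lutidine, CH2Cl2, −78 → 0 °C; aq. NaHCO3
Reagents that add atoms: triethylsilyl trifluoromethanesulfonate, CC[Si](CC)(CC)OS(=O)(=O)C(F)(F)F
Why: Silylation with a silyl triflate, which is reactive enough for the hindered tertiary C4 hydroxyl as well as the neopentyl-type C2 hydroxyl; both ethers are needed so that neither oxygen can add to the olefin, the alkyne or the later C6 carbonyl.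

Step 10
Reactants: 18 bis(triethylsilyl) ether (C5 vinyl, C1 but-2-ynyl)
Product: 19 C5 acetyl compound (C6 ketone, C7 methyl; C1 methyl and but-2-ynyl; C2 and C4 triethylsilyl ethers; 1R,2S,4R,5R)
Conditions: PdCl2 (20 mol %), CuCl, O2 (1 atm), DMF/H2O (7:1), rt
Reagents that add atoms: water, O
Why: Tsuji–Wacker oxidation: Markovnikov hydroxypalladation of the monosubstituted olefin and β-hydride elimination give the methyl ketone; the internal alkyne is hydrated far more slowly and, being trans to the vinyl group on ring A, cannot reach it for a palladium-mediated enyne cyclisation.

Step 11
Reactants: 19 C5 acetyl compound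
Product: 20 C6 tert-butyldimethylsilyl enol ether (C6=C7 terminal enol ether; C1 but-2-ynyl; C2 and C4 triethylsilyl ethers; 1R,2S,4R,5S)
Conditions: t-BuMe2SiOTf, Et3N, CH2Cl2, −78 → 0 °C; aq. NaHCO3
Reagents that add atoms: tert-butyldimethylsilyl trifluoromethanesulfonate, CC(C)(C)[Si](C)(C)OS(=O)(=O)C(F)(F)F
Why: Soft enolisation (silyl triflate and tertiary amine): of the two α-positions only the C7 methyl is accessible, C5–H lying between two quaternary carbons, so the terminal enol ether forms; no metal enolate is generated, which avoids β-elimination of the C4 silyloxy group.

Step 12
Reactants: 20 C6 tert-butyldimethylsilyl enol ether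
Product: 21 trans-fused bicyclic C6 ketone (ring B closed, C8=C9 olefin, C8 methyl; C2 and C4 triethylsilyl ethers; 1R,2S,4R,5R)
Conditions: Ph3PAuNTf2 (5 mol %), CH2Cl2/MeOH (10:1), rt
Reagents that add atoms: none
Why: Monovalent-gold-catalysed carbocyclisation of a silyl enol ether onto an alkyne (Conia-ene type): the cationic gold complex activates the alkyne, C7 attacks C8 anti to gold in the 7-endo-dig mode, methanol takes the silyl group and protodeauration at C9 leaves the C8=C9 olefin and the C6 ketone. The endo mode is expected to be favoured by the methyl-capped internal alkyne and by the trans disposition of the two arms, which makes the six-membered exo ring (two trigonal carbons in a trans-fused hydrindane) the more strained; no stereocentre is created and the trans ring fusion is inherited from step 7.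

Step 13
Reactants: 21 trans-fused bicyclic C6 ketone
Product: 22 C6 equatorial alcohol (hydroxyl on the face of H5; C2 and C4 triethylsilyl ethers; 1R,2S,4R,5S,6S)
Conditions: Li, NH3(l)/THF, t-BuOH, −78 °C; then NH4Cl
Reagents that add atoms: none
Why: Dissolving-metal reduction, which gives the thermodynamically preferred alcohol: the C6 oxygen ends equatorial on ring B, on the face of H5, and H6 is placed on the face of the angular methyl, as in the target. A hydride reagent would be expected to approach from the open face, away from the syn-axial angular methyl, and give the axial epimer instead; the isolated trisubstituted olefin and the silyl ethers are inert to lithium in ammonia.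

Step 14
Reactants: 22 C6 equatorial alcohol; 23 4-methoxybenzoyl chloride
Product: 24 C6 4-methoxybenzoate with C2 and C4 triethylsilyl ethers (1R,2S,4R,5S,6S)
Conditions: 23, Et3N, DMAP (cat.), CH2Cl2, 0 °C → rt; aq. NaHCO3
Reagents that add atoms: none
Why: DMAP-catalysed acylation with the acid chloride; the C6 hydroxyl is the only free hydroxyl and, being equatorial, is accessible.

Step 15
Reactants: 24 C6 4-methoxybenzoate bis(triethylsilyl) ether
Product: 25 C6 4-methoxybenzoate C2,C4-diol (1R,2S,4R,5S,6S)
Conditions: HF·pyridine, pyridine, THF, 0 °C → rt
Reagents that add atoms: none
Why: Fluoride cleavage of both triethylsilyl ethers under weakly acidic, buffered conditions, chosen over basic fluoride to avoid ester cleavage or acyl shift from C6 to the C4 hydroxyl.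

Step 16
Reactants: 25 C6 4-methoxybenzoate C2,C4-diol
Product: 26 target, the C2 ketone with C4 hydroxyl and C6 4-methoxybenzoate (1R,4R,5S,6S)
Conditions: Dess–Martin periodinane, NaHCO3, CH2Cl2, 0 °C → rt
Reagents that add atoms: none
Why: Dess–Martin oxidation of the secondary C2 carbinol; the tertiary C4 hydroxyl cannot be oxidised and the ester and olefin are inert. The β-hydroxy ketone appears only in this last, buffered and non-basic step, so retro-aldol cleavage and dehydration are avoided.

Compound list

1 | 3-methylbutanal (isovaleraldehyde) | CC(C)CC=O | starting material
2 | formaldehyde (37 % aqueous) | C=O | starting material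
3 | 3-methyl-2-methylidenebutanal | CC(C)C(=C)C=O | intermediate
4 | 3-methyl-2-methylidenebutan-1-ol | CC(C)C(=C)CO | intermediate
5 | [(2R)-2-(propan-2-yl)oxiran-2-yl]methanol | OC[C@]1(C(C)C)CO1 | intermediate
6 | 2-ethyl-1,3-dithiane | CCC1SCCCS1 | starting material
7 | 2-ethyl-2-lithio-1,3-dithiane (not isolated) | [Li]C1(CC)SCCCS1 | intermediate
8 | (2R)-2-[(2-ethyl-1,3-dithian-2-yl)methyl]-3-methylbutane-1,2-diol | OC[C@](O)(C(C)C)CC1(CC)SCCCS1 | intermediate
9 | (2R)-2-[(2-ethyl-1,3-dithian-2-yl)methyl]-2-hydroxy-3-methylbutanal | O=C[C@](O)(C(C)C)CC1(CC)SCCCS1 | intermediate
10 | (2R)-2-hydroxy-4-oxo-2-(propan-2-yl)hexanal (not isolated) | O=C[C@](O)(C(C)C)CC(=O)CC | intermediate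
11 | (4R)-3,4-dihydroxy-2-methyl-4-(propan-2-yl)cyclopentan-1-one, epimers at the two new carbons (not isolated) | CC1C(O)[C@](O)(C(C)C)CC1=O | intermediate
12 | (4R)-4-hydroxy-2-methyl-4-(propan-2-yl)cyclopent-2-en-1-one | CC1=C[C@](O)(C(C)C)CC1=O | intermediate
13 | vinylmagnesium bromide | C=C[Mg]Br | starting material
14 | 1-bromobut-2-yne | CC#CCBr | starting material
15 | bis(bromomagnesium) enolate–alkoxide: C1=C2 enolate of the conjugate adduct, C5 vinyl anti to isopropyl (not isolated) | CC1=C(O[Mg]Br)C[C@@](O[Mg]Br)(C(C)C)[C@@H]1C=C | intermediate
16 | (2R,3R,4R)-2-(but-2-yn-1-yl)-3-ethenyl-4-hydroxy-2-methyl-4-(propan-2-yl)cyclopentan-1-one | CC#CC[C@@]1(C)C(=O)C[C@@](O)(C(C)C)[C@@H]1C=C | intermediate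
17 | (1R,3S,4R,5R)-4-(but-2-yn-1-yl)-5-ethenyl-4-methyl-1-(propan-2-yl)cyclopentane-1,3-diol | CC#CC[C@@]1(C)[C@@H](O)C[C@@](O)(C(C)C)[C@@H]1C=C | intermediate
18 | bis(triethylsilyl) ether of 17 | CC#CC[C@@]1(C)[C@@H](O[Si](CC)(CC)CC)C[C@@](O[Si](CC)(CC)CC)(C(C)C)[C@@H]1C=C | intermediate
19 | C5 acetyl compound, C2 and C4 triethylsilyl ethers | CC#CC[C@@]1(C)[C@@H](O[Si](CC)(CC)CC)C[C@@](O[Si](CC)(CC)CC)(C(C)C)[C@@H]1C(C)=O | intermediate
20 | C6 tert-butyldimethylsilyl enol ether (C6=C7), C2 and C4 triethylsilyl ethers | CC#CC[C@@]1(C)[C@@H](O[Si](CC)(CC)CC)C[C@@](O[Si](CC)(CC)CC)(C(C)C)[C@@H]1C(=C)O[Si](C)(C)C(C)(C)C | intermediate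
21 | trans-fused bicyclic C6 ketone with C8=C9 olefin, C2 and C4 triethylsilyl ethers | O=C1CC(C)=CC[C@@]2(C)[C@@H](O[Si](CC)(CC)CC)C[C@@](O[Si](CC)(CC)CC)(C(C)C)[C@H]12 | intermediate
22 | C6 equatorial alcohol, C2 and C4 triethylsilyl ethers | O[C@H]1CC(C)=CC[C@@]2(C)[C@@H](O[Si](CC)(CC)CC)C[C@@](O[Si](CC)(CC)CC)(C(C)C)[C@H]12 | intermediate
23 | 4-methoxybenzoyl chloride | COc1ccc(C(Cl)=O)cc1 | starting material
24 | C6 4-methoxybenzoate, C2 and C4 triethylsilyl ethers | COc1ccc(C(=O)O[C@H]2CC(C)=CC[C@@]3(C)[C@@H](O[Si](CC)(CC)CC)C[C@@](O[Si](CC)(CC)CC)(C(C)C)[C@H]23)cc1 | intermediate
25 | C6 4-methoxybenzoate, C2 secondary and C4 tertiary alcohols | COc1ccc(C(=O)O[C@H]2CC(C)=CC[C@@]3(C)[C@@H](O)C[C@@](O)(C(C)C)[C@H]23)cc1 | intermediate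
26 | CNP0232277.1: C2 ketone, C4 hydroxyl, C6 4-methoxybenzoate | COc1ccc(C(=O)O[C@H]2CC(C)=CC[C@@]3(C)C(=O)C[C@@](O)(C(C)C)[C@H]23)cc1 | target

Total step count: 16. Longest linear sequence: 16 steps (1 → 26); 2, 6, 13, 14 and 23 are purchased and enter along the way.

Steps least certain to work

**Step 7 (key step).** Most likely failures are incomplete C-alkylation of the hindered tetrasubstituted magnesium enolate, proton transfer that moves the enolate towards C3 before it is alkylated, competing 1,2-addition, and erosion of facial selectivity at C5 if the alkoxide and the isopropyl group do not discriminate as expected. Fallback, from 12 back to 16: the two bond formations are separated. Addition of 13 with catalytic CuBr·SMe2 in the presence of Me3SiCl, which accelerates the addition, traps the enolate and silylates the alkoxide, should give the bis(trimethylsilyl) compound F1. MeLi then releases the lithium enolate F2 (not isolated), which is alkylated with 14 in THF/DMPU to the C4 trimethylsilyl ether F3. Citric acid in methanol removes the silyl group and gives 16.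

**Step 12 (gold closure).** The most likely failure is closure in the 6-exo mode (attack of C7 on C9) in competition with the 7-endo mode, because the alkyne is only weakly biased; loss of the enol ether to the methyl ketone by protodesilylation and migration of the new olefin into conjugation are secondary risks. Fallback, from 20 back to 21: a radical closure. N-Iodosuccinimide in THF at 0 °C should convert the enol ether into the α-iodo ketone F4. Slow addition of Bu3SnH with azobisisobutyronitrile in benzene at 80 °C then generates the C7 radical, for which endo closure onto C8 is the mode expected of a radical next to a carbonyl lying inside the forming ring; the C9 vinyl radical takes hydrogen from the stannane and gives 21.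

**Step 13 (C6 reduction).** Two processes can spoil it: base-induced migration of the C8=C9 olefin into conjugation before electron transfer, followed by over-reduction, and incomplete thermodynamic control giving some axial alcohol. Fallback, from 21 back to 24: reduction with inversion. LiBH(s-Bu)3 at −78 °C is expected to attack from the open face and give the axial C6 epimer F5. Mitsunobu esterification of F5 with 4-methoxybenzoic acid (PPh3, diisopropyl azodicarboxylate) inverts C6 and installs the ester in one operation, giving 24.

**Step 10 (Wacker oxidation).** The vinyl group sits on a carbon flanked by two quaternary centres and has a homoallylic oxygen, so slow turnover and attack of water at the terminal carbon (aldehyde formation) are the likely failures. Fallback, from 18 back to 19: m-chloroperbenzoic acid epoxidises the vinyl group (the alkyne reacting far more slowly) to the epoxide F6. LiEt3BH opens it at the terminal carbon to the C6 secondary alcohol F7, and Dess–Martin oxidation gives 19.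

**Step 4 (epoxide opening).** A tertiary carbanion must attack a CH2 attached to a quaternary carbon, so slow substitution and decomposition of the anion on warming are the risks. Fallback, from 5 back to 8: a two-stage assembly. 1,3-Dithiane, lithiated with n-BuLi and far less hindered, opens 5 to the monosubstituted dithiane diol F8. After deprotonation of both hydroxyls and the dithiane C–H with excess n-BuLi, iodoethane alkylates carbon and gives 8.

## Further compounds

F1 | step 7 | bis(trimethylsilyl) compound: C1=C2 trimethylsilyl enol ether, C4 trimethylsilyl ether, C5 vinyl | CC1=C(O[Si](C)(C)C)C[C@@](O[Si](C)(C)C)(C(C)C)[C@@H]1C=C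
F2 | step 7 | lithium enolate (C1=C2) of the conjugate adduct, C4 trimethylsilyl ether (not isolated) | CC1=C(O[Li])C[C@@](O[Si](C)(C)C)(C(C)C)[C@@H]1C=C
F3 | step 7 | C4 trimethylsilyl ether of 16 | CC#CC[C@@]1(C)C(=O)C[C@@](O[Si](C)(C)C)(C(C)C)[C@@H]1C=C
F4 | step 12 | α-iodo ketone: C5 iodoacetyl compound, C2 and C4 triethylsilyl ethers | CC#CC[C@@]1(C)[C@@H](O[Si](CC)(CC)CC)C[C@@](O[Si](CC)(CC)CC)(C(C)C)[C@@H]1C(=O)CI
F5 | step 13 | C6 axial alcohol (C6 epimer of 22) | O[C@@H]1CC(C)=CC[C@@]2(C)[C@@H](O[Si](CC)(CC)CC)C[C@@](O[Si](CC)(CC)CC)(C(C)C)[C@H]12
F6 | step 10 | C6–C7 epoxide of 18 (epimers at C6) | CC#CC[C@@]1(C)[C@@H](O[Si](CC)(CC)CC)C[C@@](O[Si](CC)(CC)CC)(C(C)C)[C@@H]1C2CO2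
F7 | step 10 | C6 secondary alcohol (1-hydroxyethyl at C5, epimers at C6) | CC#CC[C@@]1(C)[C@@H](O[Si](CC)(CC)CC)C[C@@](O[Si](CC)(CC)CC)(C(C)C)[C@@H]1C(C)O
F8 | step 4 | (2R)-2-[(1,3-dithian-2-yl)methyl]-3-methylbutane-1,2-diol | OC[C@](O)(C(C)C)CC1SCCCS1
A1 | alternative 1 | alkenyl triflate aldehyde: C4=C5 enol triflate, C2 tert-butyldimethylsilyl ether, (Z)-C8=C9 side chain on C1 ending in the C6 aldehyde | O=CC/C(C)=C\C[C@@]1(C)[C@@H](O[Si](C)(C)C(C)(C)C)CC=C1OS(=O)(=O)C(F)(F)F
A2 | alternative 1 | bicyclic allylic alcohol: C6 hydroxyl, C4=C5 and C8=C9 olefins, C2 tert-butyldimethylsilyl ether | O[C@H]1CC(C)=CC[C@@]2(C)[C@@H](O[Si](C)(C)C(C)(C)C)CC=C12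
A3 | alternative 2 | (5R)-2-diazo-5-(2-methoxy-4-methylphenyl)-6-methyl-5-[(triethylsilyl)oxy]heptan-3-one | CC(=[N+]=[N-])C(=O)C[C@@](O[Si](CC)(CC)CC)(C(C)C)c1ccc(C)cc1OC
A4 | alternative 2 | 8a-methylazulenone triene: C5=C6 methyl enol ether, C7=C8 and C9=C10 olefins, C4 triethylsilyl ether | COC1=C2[C@](O[Si](CC)(CC)CC)(C(C)C)CC(=O)[C@]2(C)C=CC(C)=C1
A5 | alternative 3 | 5-[(tert-butyldimethylsilyl)oxy]-4,7-diethenyl-3,7-dimethyloxepan-2-one (either C3 epimer) | C=C[C@@]1(C)C[C@H](O[Si](C)(C)C(C)(C)C)[C@@H](C=C)C(C)C(=O)O1
A6 | alternative 3 | cycloheptenecarboxylic acid: C1 quaternary with the C2 carboxyl, C5 vinyl, C6 tert-butyldimethylsilyl ether, C8=C9 olefin | CC1=CC[C@@](C)(C(=O)O)[C@H](C=C)[C@@H](O[Si](C)(C)C(C)(C)C)C1
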